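The data are calculated with constants of no real substance; scatter was added.

The ratio I watched was the loss ratio: solid substrate lost per hour in one run over that in another, each lost fraction of the charge multiplied by the charge.

in all of them: free enzyme 0.01 mol%

| charge | solid substrate | second substrate | remark |
|---|---|---|---|
| Sunday's | 0.16 M | 0.55 equiv | run made earlier |
| Friday's | 0.16 M | 2.2 equiv | run made earlier |
| Wednesday's | 0.080 M | 1.1 equiv | run made earlier |
| flask | 0.16 M | 1.10 equiv |  |

| run | time / h | target / % | solid substrate / % |
|---|---|---|---|
| Sunday's | 0.833 | 1.2 | 99.2 |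
| Sunday's | 2.50 | 6.3 | 94.5 |
| Sunday's | 4.00 | 9.1 | 89.3 |
| Sunday's | 6.00 | 13.2 | 83.1 |
| Sunday's | 10.0 | 26.5 | 73.2 |
| Sunday's | 12.0 | 29.7 | 68.3 |
| Sunday's | 15.0 | 37.8 | 57.7 |
| Friday's | 1.33 | 2.2 | 96.2 |
| Friday's | 2.00 | 2.2 | 94.8 |
| Friday's | 3.00 | 7.6 | 91.6 |
| Friday's | 4.00 | 9.4 | 87.2 |
| Friday's | 6.00 | 14.1 | 85.3 |
| Friday's | 10.0 | 25.2 | 73.7 |
| Friday's | 15.0 | 39.3 | 58.4 |
| Wednesday's | 1.33 | 2.4 | 91.6 |
| Wednesday's | 2.50 | 5.9 | 86.3 |
| Wednesday's | 4.00 | 13.9 | 78.1 |
| Wednesday's | 8.00 | 32.4 | 56.7 |
| Wednesday's | 15.0 | 63.9 | 20.3 |

(each reading ± 1 percentage point)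

1. apparent order in second substrate when 50% of the solid substrate are converted (what has only dissolved counts as not reacted) (percent change of the rate of making target for one percent more second substrate charged)
2. apparent order in free enzyme when 50% of the solid substrate are converted (what has only dissolved counts as not reacted) (percent change of the rate of making target for one percent more free enzyme charged)
3. factor on the rate of making target when 50% of the solid substrate are converted (what has only dissolved counts as not reacted) if free enzyme is charged twice over

- solid, in amounts per volume of the solution: solid substrate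
- at the start none of the solid substrate is in solution
- what has only dissolved of solid substrate counts as not reacted

Wednesday's run held half the free enzyme concentration of Sunday's, at equal second substrate concentration as charged, but also half the solid substrate, which I assumed not to matter. In Sunday's run, target trailed the solid loss by 4.50% of the charge against 42.3% lost, so I took solid loss as the measure of the rate of making target. By 15.0 h, Wednesday's run had lost 79.7% of its smaller charge:

loss ratio, Wednesday's over Sunday's = 0.942

order in free enzyme = 0.0861; factor on doubling = 1.06

This reading stands nearer 1 than 0.5, and I read that as dissolution being the rate-limiting step. Friday's over Sunday's, with 4.00 times the second substrate, read 0.983, so I took the order in second substrate as zero within the scatter. One number was not quite enough: it averages Sunday's run up to 42.3% lost, less than the 50% asked.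

The forecast gave 0.04, 0.12 and 1.08, on the ground “So dissolution limits the rate”; its enzyme order stands above mine.

The flask gave 0.053, 0.060 and 1.03.

    starting material + free enzyme ⇌ first complex (K = 210 M⁻¹, k = 30.8 M⁻¹ s⁻¹)
    first complex ⇌ loaded enzyme + first product (K = 0.140 M, k = 2.89 s⁻¹)
    second substrate + loaded enzyme ⇌ second complex (K = 18.0 M⁻¹, k = 13.9 M⁻¹ s⁻¹)
    second complex → free enzyme + target (k = 1.59 s⁻¹)
    solid substrate ⇌ starting material, rate k5*(cs5 - [starting material]) while solid is left; crystals form when [starting material] > cs5 (solubility = 0.110 M, k = 1.13 × 10⁻⁵ s⁻¹)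

The flask made target at 0.00428 M h⁻¹ at 19.2 h. By 25.0 h it had lost 67.9% of its charge, and Wednesday's run over this flask, which held twice the free enzyme and twice the second substrate, gave a loss ratio of 0.978.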